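## Structural features

The target is a flavonol: a 4H-chromen-4-one (benzene ring A fused at C4a–C8a to pyranone ring C) with a 4-methoxyphenyl group (ring B) at C2, an enolic hydroxyl at C3 and phenolic hydroxyls at C5 and C7. C8 bears a 2-methylbut-3-en-2-yl (1,1-dimethylallyl) group, so a quaternary benzylic carbon sits between the C7 oxygen and the ring oxygen at C8a, while C6 is unsubstituted. There is no stereocentre and no stereogenic double bond; the problem is one of regiochemistry and functional-group compatibility. The fragile parts are the electron-rich 1,3,5-trioxygenated ring A, the oxidisable C3 enol, the terminal alkene (which rules out hydrogenolysis and can be attacked by the C7 hydroxyl under strong acid) and the ring B methyl ether, which forbids methyl ethers as protecting groups elsewhere. The real difficulty is the tert-alkyl group at C8: substitution or Claisen chemistry on a phloroglucinol-type ring does not separate C8 from C6 reliably, and a quaternary carbon cannot be coupled onto so crowded a position. The key step uses the fact that the six carbons of ring A come from three sources: C4a and C8a are C5 and C6 of a preformed 4-pyranone (ring C), C5 and C8 are the carbonyl and alpha carbons of a ketene, and C6 and C7 are the two carbons of an oxygenated alkyne. The C5 hydroxyl is then the ketene oxygen, the C7 oxygen the alkyne oxygen, the C6 hydrogen the alkyne hydrogen and the C8 side chain the ketene substituent, so the pattern is fixed by connectivity and not by selectivity.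

## Logic of the disconnections

**23 from 21.** Only the O–Si bond at C7 and the O–CH2 bond of the acetal at C3 are cut. Neither hydroxyl can be carried free through carbanion, diazo and ketene chemistry; the C5 hydroxyl needs no protection because the ring-forming step creates it, chelated to the C4 carbonyl. The gain is that both groups leave without hydrogenation and without a Lewis acid. The forward step must spare the terminal alkene and the ring B methyl ether, and is run in one flask through 22.

**21 from 12 and 16.** C5–C6, C7–C8 and C5–C4a are cut, which removes ring A altogether. A fourth bond, C8–C(quaternary), is traced back to an acyl–C(quaternary) bond in 12, because the side chain reaches C8 by a 1,2-shift. The reason is that all four substituents of ring A then follow from which atoms the two partners supply, and the aryl–tert-alkyl bond is never made on an existing arene. The gain is a bicyclic, fully substituted ring system reduced to a monocyclic heterocycle and a two-carbon unit. The forward step needs clean ketene formation from 12, cycloaddition at a hindered disubstituted ketene, and ring closure onto a pyranone C=C bond.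

**16 from 13.** The O–C(sp) and O–Si bonds are cut. The reason is that 16 is not a dependable catalogue item, and the gain is that it comes in one operation from 13. The demand is oxygen transfer to the acetylide and silylation at oxygen, not at carbon.

**12 from 11.** The C=N2 bond is cut. The methylene of 11 lies between a ketone and a vinylogously activating pyranone, and the other alpha carbon is quaternary, so only one diazo ketone can form. The gain is a plain ketone; the demand is sufficient acidity for direct diazo transfer.

**11 from 7 and 9.** The bond between the side-chain methylene and the ketone carbonyl is cut. This turns the chain into the 6-methyl group of 7, acidic by vinylogy, and into 9, which has no alpha hydrogen. The gain is a convergent union of ring C with the whole side chain; the demand is acylation of the extended enolate at carbon, not at oxygen.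

**9 from 8.** Only the C–Cl bond is cut, because the acid must be activated for C-acylation. 8 is a catalogue compound that already holds the quaternary carbon and the vinyl group, and the demand is only that the chloride is used without purification.

**7 from 5 and 6.** The C2–aryl bond is cut. Ring B arrives with 6 and the C3 oxygen is already in place, so no later oxidation at C3 is needed. The demand is a cross-coupling at a beta-bromo enone under base that the pyranone tolerates.

**5 from 4.** The O–CH2 bond of the acetal is cut. The enolic hydroxyl must be masked before palladium, amide base and diazo chemistry; the gain is the free enol 4, and the demand is O-alkylation without attack on the C–Br bond.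

**4 from 3.** The C–Br bond is cut. The enolic hydroxyl of 3 directs the halogen to the adjacent ring carbon, which fixes the aryl group next to the C3 oxygen. The demand is monobromination at that carbon and not at the other ring CH or the methyl group.

**3 from 2.** The new C–H bond of the methyl group is traced back to a C–Cl bond. The gain is that the methyl group comes from a functionalised carbon already present; the demand is reduction without touching the ring.

**2 from 1.** The C–Cl bond is traced back to the C–OH bond of 1, a cheap fermentation product that carries the pyranone, the oxygen pattern and the future C8 carbon. The demand is substitution of the primary alcohol in the presence of the free enol.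

## Other disconnections considered

Alternative 1: The cut is at the two C–CH3 bonds of the quaternary side-chain carbon. That carbon is traced back to C3 of a benzofuran-2(3H)-one whose ring oxygen is the future O1 and whose carbonyl carbon is the future vinyl CH.
- Forward key step: the enolate of 4,6-bis(methoxymethoxy)-1-benzofuran-2(3H)-one A2 would be methylated twice with base and a methyl halide. This would give 4,6-bis(methoxymethoxy)-3,3-dimethyl-1-benzofuran-2(3H)-one A1 as the product of the key step. Reduction of A1 to the lactol oxidation level and methylenation would then give 3,5-bis(methoxymethoxy)-2-(2-methylbut-3-en-2-yl)phenol A3 with the complete side chain.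
- In favour: this is ordinary enolate alkylation at an unhindered sp3 carbon. The lactone ties the side chain to the correct ring position, so placement of the quaternary carbon is as secure as in the chosen plan. In precedent the step from A2 to A1 is the better of the two key steps.
- Against: it solves only the side chain. From A3 ring C must still be built by ortho-acylation, chalcone formation and oxidative cyclisation, on a ring with acid-labile acetals and an acid-sensitive ortho tert-allyl phenol. Oxidative flavonol closure of chalcones oxygenated next to the carbonyl-bearing carbon tends to divert to aurones. O-methylation of the aromatic enolate of A2 could also compete.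
- Comparison: the mechanism is safer step by step, but the structure is assembled linearly, and some thirteen to fifteen steps are estimated against eleven.

Alternative 2: The cut is at C3–C4 and C2=C3 of ring C.
- Forward key step: triphenyl{[2-(trimethylsilyl)ethoxy]methylidene}-λ5-phosphane A6 would be acylated by 2-(chlorocarbonyl)-3,5-bis(methoxymethoxy)-6-(2-methylbut-3-en-2-yl)phenyl 4-methoxybenzoate A5 to form C3–C4. The keto ylide would then olefinate the neighbouring aryl ester carbonyl and give 5,7-bis(methoxymethoxy)-2-(4-methoxyphenyl)-8-(2-methylbut-3-en-2-yl)-3-[2-(trimethylsilyl)ethoxy]-4H-chromen-4-one A4 as the product of the key step.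
- In favour: ring C, the C3 oxygen and ring B arrive in one convergent operation with inherent regiochemistry, equal to the chosen plan on that point. It needs no photochemistry, which is an advantage. Intramolecular ester olefination of acyl ylides to chromones is a known reaction type, so the closure to A4 is better precedented than the chosen key step.
- Against: A5 already contains the C8 tert-allyl group on a hexasubstituted benzene, so the central problem is only moved into the synthesis of A5. An acid chloride must be made beside two acetals and a neighbouring aryl ester. An ylide such as A6 is unstabilised and thermally labile, and the ester carbonyl to be olefinated is crowded by the ortho tert-alkyl group.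
- Comparison: step count is about equal (eleven to thirteen estimated); the uncertainty sits in the precursor and not in the ring closure.

Alternative 3: The cut is at C3–C4 only.
- Forward key step: a thiazolium-derived carbene would convert the aromatic aldehyde of 2-[1-(4-methoxyphenyl)-2-oxoethoxy]-4,6-bis(methoxymethoxy)-3-(2-methylbut-3-en-2-yl)benzaldehyde A8 into an acyl anion equivalent that adds to the aliphatic aldehyde. This would give racemic trans-3-hydroxy-5,7-bis(methoxymethoxy)-2-(4-methoxyphenyl)-8-(2-methylbut-3-en-2-yl)-2,3-dihydro-4H-chromen-4-one A7 (the (2R,3R) enantiomer is the one drawn). Dehydrogenation and deprotection of A7 would follow.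
- In favour: the closure is catalytic, metal-free and mild. It sets the C3 oxygen directly, and the two stereocentres of A7 do not matter because dehydrogenation removes them. Intramolecular benzoin closure to chroman-4-ones is closer to precedent than the chosen key step, which is a real advantage.
- Against: the aldehyde that must become the acyl anion is flanked by two ortho substituents. If the carbene adds to the other, alpha-aryloxy aldehyde instead, expulsion of the phenoxide is the expected course. A8 needs alkylation of a hindered phenol with an alpha-halo arylacetaldehyde equivalent, an extra oxidation is required, and A8 again presupposes the C8 tert-allyl ring.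
- Comparison: the mechanism is milder, but chemoselectivity is doubtful and the sequence is longer (twelve to fourteen steps estimated).

Key step: step 10

**Remarks on the chemistry.**
- Bond count of the key step: three new ring bonds (C5–C6, C7–C8 and C5–C4a) close ring A. The 1,2-shift in addition moves the tert-alkyl group from the acyl carbon of 12 to the future C8, so one further C–C bond is formed and one is broken.
- Assumption: the long-wavelength diazo band of 12 is taken to lie beyond 420 nm, clear of the arylpyranone chromophore, so that 450 nm light excites the diazo group alone.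
- The target has no stereocentre; 18 and 20 each carry one transient stereocentre and form as racemates.

## Route

Step 1
Reactants: 1 kojic acid (5-hydroxy-2-(hydroxymethyl)-4H-pyran-4-one)
Product: 2 2-(chloromethyl)-5-hydroxy-4H-pyran-4-one
Conditions: SOCl2 (neat), 20 °C
Reagents that add atoms: thionyl chloride O=S(Cl)Cl
Why: Deoxychlorination of the primary alcohol through its chlorosulfite; the enolic hydroxyl is not displaced and any chlorosulfite formed there is hydrolysed on work-up.

Step 2
Reactants: 2 2-(chloromethyl)-5-hydroxy-4H-pyran-4-one
Product: 3 5-hydroxy-2-methyl-4H-pyran-4-one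
Conditions: Zn, conc. HCl, H2O, 70 °C
Reagents that add atoms: none
Why: Dissolving-metal reduction of a vinylogous alpha-chloro ketone: zinc inserts readily and protonation of the dienolate at the exocyclic carbon gives the methyl group, the ring being left intact.

Step 3
Reactants: 3 5-hydroxy-2-methyl-4H-pyran-4-one
Product: 4 2-bromo-3-hydroxy-6-methyl-4H-pyran-4-one
Conditions: NBS, MeCN, 0 to 20 °C
Reagents that add atoms: N-bromosuccinimide O=C1CCC(=O)N1Br
Why: Electrophilic bromination of the enol: the hydroxyl activates only the adjacent ring carbon (beta carbon of the enol, alpha to the ring oxygen), so one equivalent should brominate there and not at the other ring CH or the methyl group.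

Step 4
Reactants: 4 2-bromo-3-hydroxy-6-methyl-4H-pyran-4-one
Product: 5 2-bromo-3-(methoxymethoxy)-6-methyl-4H-pyran-4-one
Conditions: MOMCl, iPr2NEt, CH2Cl2, 0 to 20 °C
Reagents that add atoms: chloromethyl methyl ether COCCl
Why: Williamson-type O-alkylation of the acidic enolic hydroxyl by the alpha-chloro ether; the acetal withstands the bases, the diazo transfer, light and heat of the later steps.

Step 5
Reactants: 5 2-bromo-3-(methoxymethoxy)-6-methyl-4H-pyran-4-one; 6 (4-methoxyphenyl)boronic acid
Product: 7 3-(methoxymethoxy)-2-(4-methoxyphenyl)-6-methyl-4H-pyran-4-one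
Conditions: Pd(PPh3)4 (5 mol %), K2CO3, 1,4-dioxane/H2O, 85 °C
Reagents that add atoms: none
Why: Suzuki–Miyaura coupling: the C–Br bond of a beta-bromo enone adds readily to zerovalent palladium, and transmetalation and reductive elimination place ring B next to the protected C3 oxygen.

Step 6
Reactants: 8 2,2-dimethylbut-3-enoic acid
Product: 9 2,2-dimethylbut-3-enoyl chloride
Conditions: (COCl)2, DMF (cat.), CH2Cl2, 0 to 20 °C; concentrated, used crude
Reagents that add atoms: oxalyl chloride O=C(Cl)C(=O)Cl
Why: Acid chloride formation through the Vilsmeier-type chloroiminium catalyst; with no alpha hydrogen neither isomerisation nor ketene formation can interfere.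

Step 7
Reactants: 7 3-(methoxymethoxy)-2-(4-methoxyphenyl)-6-methyl-4H-pyran-4-one; 9 2,2-dimethylbut-3-enoyl chloride
Product: 11 6-(3,3-dimethyl-2-oxopent-4-en-1-yl)-3-(methoxymethoxy)-2-(4-methoxyphenyl)-4H-pyran-4-one, via lithium dienolate 10 (not isolated)
Conditions: LiN(SiMe3)2 (2.2 equiv), THF, −78 °C; then 9, −78 to −20 °C; aq. NH4Cl
Reagents that add atoms: none
Why: Lateral (vinylogous) deprotonation of the 6-methyl group gives extended enolate 10, which should be acylated at the exocyclic carbon because only that mode restores the pyranone (Claisen-type C-acylation). The second equivalent of base takes up the more acidic methylene proton of 11, and 9 cannot be turned into a ketene by the amide base.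

Step 8
Reactants: 11 6-(3,3-dimethyl-2-oxopent-4-en-1-yl)-3-(methoxymethoxy)-2-(4-methoxyphenyl)-4H-pyran-4-one
Product: 12 6-(1-diazo-3,3-dimethyl-2-oxopent-4-en-1-yl)-3-(methoxymethoxy)-2-(4-methoxyphenyl)-4H-pyran-4-one
Conditions: 4-AcNHC6H4SO2N3, DBU, MeCN, 0 to 20 °C
Reagents that add atoms: 4-acetamidobenzenesulfonyl azide CC(=O)Nc1ccc(cc1)S(=O)(=O)N=[N+]=[N-]
Why: Regitz diazo transfer: the methylene is activated by the ketone and, vinylogously, by the pyranone carbonyl, so its enolate attacks the terminal azide nitrogen and the triazene collapses to the diazo compound and the sulfonamide. The other alpha carbon is quaternary, so only one product is possible.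

Step 9
Reactants: 13 ethyne (acetylene)
Product: 16 (ethynyloxy)tri(propan-2-yl)silane, via ethynyllithium 14 (not isolated), via lithium ethynolate 15 (not isolated)
Conditions: 13 (saturated THF), n-BuLi, −78 °C; t-BuOOLi (from t-BuOOH, LiN(SiMe3)2), −78 to −10 °C; iPr3SiOTf, −78 to 0 °C; distillation
Reagents that add atoms: tert-butyl hydroperoxide CC(C)(C)OO; tri(propan-2-yl)silyl trifluoromethanesulfonate CC(C)[Si](OS(=O)(=O)C(F)(F)F)(C(C)C)C(C)C
Why: Electrophilic oxygenation of a lithium acetylide by lithium tert-butyl peroxide (ynolate formation) followed by O-silylation, a sequence established for terminal alkynes and applied here to the parent acetylide. Excess acetylene holds back disproportionation of 14, and the bulky silyl group favours reaction at oxygen and makes the ynol ether isolable.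

Step 10
Reactants: 12 6-(1-diazo-3,3-dimethyl-2-oxopent-4-en-1-yl)-3-(methoxymethoxy)-2-(4-methoxyphenyl)-4H-pyran-4-one; 16 (ethynyloxy)tri(propan-2-yl)silane
Product: 21 5-hydroxy-3-(methoxymethoxy)-2-(4-methoxyphenyl)-8-(2-methylbut-3-en-2-yl)-7-{[tri(propan-2-yl)silyl]oxy}-4H-chromen-4-one, via ketene 17 (not isolated), via cyclobutenone 18 (not isolated), via dienylketene 19 (not isolated), via keto tautomer 20 (not isolated)
Conditions: 16 (3 equiv), hν (450 nm LED), ClCH2CH2Cl, 20 °C; then 80 °C
Reagents that add atoms: none
Why: Proposed new method: selective excitation of the diazo chromophore of 12 should expel N2 and, with 1,2-shift of the tert-alkyl group (Wolff rearrangement), give ketene 17; the closest known reaction type is the photochemical Danheiser benzannulation of aryl and heteroaryl alpha-diazo ketones with siloxyalkynes, which has not been shown for a 4-pyranone or for a ketene bearing a tert-alkyl group. The nucleophilic CH carbon of 16 attacks the ketene carbonyl carbon (C5–C6) and the siloxy carbon then bonds to the ketene alpha carbon (C7–C8), giving 3-siloxycyclobutenone 18 in a regiospecific (2+2) addition. At 80 °C 18 opens reversibly in a conrotatory four-electron process, and only the dienylketene 19 whose pyranone stands cis to the ketenyl carbon can go on, the other isomer returning through 18. Ring A is closed by a disrotatory six-electron electrocyclisation of 19 in which the ketene carbon bonds to C5 of the pyranone (C5–C4a of the chromone), helped by the weak aromaticity of the pyranone C=C bond. Enolisation of the doubly activated C4a–H of 20 then gives the chelated C5 phenol 21, and no stereocentre remains because the quaternary carbon of 18 and C4a of 20 are transient and racemic. The one selectivity needed is the orientation of the alkyne in the (2+2) step, secured by the polarisation of the ynol ether; since all four ring A substituents follow from which atoms the partners contribute, an isomer with the side chain at C6 is excluded by construction. Light is used without a transition-metal catalyst because metal carbenoids divert beta,gamma-unsaturated diazo ketones into the vinylogous Wolff pathway, and irradiation ends before any chromone chromophore is present.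

Step 11
Reactants: 21 5-hydroxy-3-(methoxymethoxy)-2-(4-methoxyphenyl)-8-(2-methylbut-3-en-2-yl)-7-{[tri(propan-2-yl)silyl]oxy}-4H-chromen-4-one
Product: 23 3,5,7-trihydroxy-2-(4-methoxyphenyl)-8-(2-methylbut-3-en-2-yl)-4H-chromen-4-one, via 5,7-diol 22 (not isolated)
Conditions: Bu4NF (1.2 equiv), THF, 0 °C; then MeOH, aq. HCl (3 M), 45 °C
Reagents that add atoms: none
Why: Fluoride cleaves the aryl silyl ether at 0 °C without touching the acetal, and acid-catalysed methanolysis of the methoxymethyl acetal in the same flask frees the C3 hydroxyl. The monosubstituted alkene is not protonated by dilute HCl at 45 °C, so cyclisation of the C7 hydroxyl onto the side chain is not expected.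

## Compound list

1 | kojic acid (5-hydroxy-2-(hydroxymethyl)-4H-pyran-4-one) | O=c1cc(CO)occ1O | starting material
2 | 2-(chloromethyl)-5-hydroxy-4H-pyran-4-one | O=c1cc(CCl)occ1O | intermediate
3 | 5-hydroxy-2-methyl-4H-pyran-4-one | Cc1cc(=O)c(O)co1 | intermediate
4 | 2-bromo-3-hydroxy-6-methyl-4H-pyran-4-one | Cc1cc(=O)c(O)c(Br)o1 | intermediate
5 | 2-bromo-3-(methoxymethoxy)-6-methyl-4H-pyran-4-one | COCOc1c(Br)oc(C)cc1=O | intermediate
6 | (4-methoxyphenyl)boronic acid | COc1ccc(B(O)O)cc1 | starting material
7 | 3-(methoxymethoxy)-2-(4-methoxyphenyl)-6-methyl-4H-pyran-4-one | COCOc1c(-c2ccc(OC)cc2)oc(C)cc1=O | intermediate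
8 | 2,2-dimethylbut-3-enoic acid | C=CC(C)(C)C(=O)O | starting material
9 | 2,2-dimethylbut-3-enoyl chloride | C=CC(C)(C)C(=O)Cl | intermediate
10 | lithium 3-(methoxymethoxy)-2-(4-methoxyphenyl)-6-methylidene-6H-pyran-4-olate | [Li+].[O-]C1=CC(=C)OC(-c2ccc(OC)cc2)=C1OCOC | intermediate (not isolated)
11 | 6-(3,3-dimethyl-2-oxopent-4-en-1-yl)-3-(methoxymethoxy)-2-(4-methoxyphenyl)-4H-pyran-4-one | COCOc1c(-c2ccc(OC)cc2)oc(CC(=O)C(C)(C)C=C)cc1=O | intermediate
12 | 6-(1-diazo-3,3-dimethyl-2-oxopent-4-en-1-yl)-3-(methoxymethoxy)-2-(4-methoxyphenyl)-4H-pyran-4-one | COCOc1c(-c2ccc(OC)cc2)oc(C(=[N+]=[N-])C(=O)C(C)(C)C=C)cc1=O | intermediate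
13 | ethyne (acetylene) | C#C | starting material
14 | ethynyllithium | [Li]C#C | intermediate (not isolated)
15 | lithium ethynolate | [Li+].[O-]C#C | intermediate (not isolated)
16 | (ethynyloxy)tri(propan-2-yl)silane | C#CO[Si](C(C)C)(C(C)C)C(C)C | intermediate
17 | 2-[5-(methoxymethoxy)-6-(4-methoxyphenyl)-4-oxo-4H-pyran-2-yl]-3,3-dimethylpenta-1,4-dien-1-one | COCOc1c(-c2ccc(OC)cc2)oc(C(=C=O)C(C)(C)C=C)cc1=O | intermediate (not isolated)
18 | 3-(methoxymethoxy)-2-(4-methoxyphenyl)-6-[1-(2-methylbut-3-en-2-yl)-4-oxo-2-{[tri(propan-2-yl)silyl]oxy}cyclobut-2-en-1-yl]-4H-pyran-4-one (racemic) | COCOc1c(-c2ccc(OC)cc2)oc(C2(C(C)(C)C=C)C(=O)C=C2O[Si](C(C)C)(C(C)C)C(C)C)cc1=O | intermediate (not isolated)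
19 | (3E)-4-[5-(methoxymethoxy)-6-(4-methoxyphenyl)-4-oxo-4H-pyran-2-yl]-5,5-dimethyl-3-{[tri(propan-2-yl)silyl]oxy}hepta-1,3,6-trien-1-one | O=C=C/C(O[Si](C(C)C)(C(C)C)C(C)C)=C(\c1cc(=O)c(OCOC)c(-c2ccc(OC)cc2)o1)C(C)(C)C=C | intermediate (not isolated)
20 | 3-(methoxymethoxy)-2-(4-methoxyphenyl)-8-(2-methylbut-3-en-2-yl)-7-{[tri(propan-2-yl)silyl]oxy}-4H-chromene-4,5(4aH)-dione (racemic) | C=CC(C)(C)C1=C2OC(-c3ccc(OC)cc3)=C(OCOC)C(=O)C2C(=O)C=C1O[Si](C(C)C)(C(C)C)C(C)C | intermediate (not isolated)
21 | 5-hydroxy-3-(methoxymethoxy)-2-(4-methoxyphenyl)-8-(2-methylbut-3-en-2-yl)-7-{[tri(propan-2-yl)silyl]oxy}-4H-chromen-4-one | C=CC(C)(C)c1c(O[Si](C(C)C)(C(C)C)C(C)C)cc(O)c2c(=O)c(OCOC)c(-c3ccc(OC)cc3)oc12 | intermediate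
22 | 5,7-dihydroxy-3-(methoxymethoxy)-2-(4-methoxyphenyl)-8-(2-methylbut-3-en-2-yl)-4H-chromen-4-one | C=CC(C)(C)c1c(O)cc(O)c2c(=O)c(OCOC)c(-c3ccc(OC)cc3)oc12 | intermediate (not isolated)
23 | 3,5,7-trihydroxy-2-(4-methoxyphenyl)-8-(2-methylbut-3-en-2-yl)-4H-chromen-4-one | C=CC(C)(C)c1c(O)cc(O)c2c(=O)c(O)c(-c3ccc(OC)cc3)oc12 | target

## Step count and least certain steps

Total: 11 steps. Longest linear sequence: 9 steps (1, 2, 3, 4, 5, 7, 8, 10, 11); steps 6 and 9 are side branches. If 3 is bought instead of made, steps 1 and 2 fall away.

**Step 10 (key step, proposed new method).** The bulky groups on both sides of the diazo ketone favour the s-E conformer, from which a free carbene is expected instead of a concerted shift. The carbene may then be captured by the neighbouring vinyl group or by other pathways before the tert-alkyl group migrates. The hindered ketene may also add the alkyne too slowly and be consumed by adventitious nucleophiles.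

The fallback uses known chemistry throughout. It sets out from boronic acid 6 and comes back to the route at target 23. 5,7-Dihydroxy-4H-chromen-4-one F1 (purchased) would be protected (NaH, MOMCl, DMF) as 5,7-bis(methoxymethoxy)-4H-chromen-4-one F2. Conjugate addition of 6, catalysed by Pd(O2CCF3)2 (a divalent palladium salt) with 2,2'-bipyridine, should give racemic 5,7-bis(methoxymethoxy)-2-(4-methoxyphenyl)-2,3-dihydro-4H-chromen-4-one F3. DDQ in dioxane would dehydrogenate it to 5,7-bis(methoxymethoxy)-2-(4-methoxyphenyl)-4H-chromen-4-one F4. Epoxidation of the C2=C3 bond with dimethyldioxirane would give racemic 4,6-bis(methoxymethoxy)-1a-(4-methoxyphenyl)-1a,7a-dihydro-7H-oxireno[2,3-b]chromen-7-one F5. HCl in methanol would open it to the flavonol and remove both acetals, giving 3,5,7-trihydroxy-2-(4-methoxyphenyl)-4H-chromen-4-one F6. Alkylation of the most acidic (C7) hydroxyl with 1-bromo-3-methylbut-2-ene (K2CO3, acetone) would give 3,5-dihydroxy-2-(4-methoxyphenyl)-7-[(3-methylbut-2-en-1-yl)oxy]-4H-chromen-4-one F7. Aromatic Claisen rearrangement (Eu(fod)3, CHCl3, 60 °C, or N,N-diethylaniline, 190 °C) would transfer the allyl unit with inversion to C8 and give 23; a further shift is blocked because the para position is C4a. This path gives up the regiochemical certainty of the key step: some C6 isomer and some alkylation at O3 must be expected and separated.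

**Step 9.** The monolithium acetylide may disproportionate on warming, oxygen transfer may be incomplete, and silylation may occur at carbon instead of oxygen; the parent ynolate is less hindered at carbon than the substituted ones for which the method is established.

The fallback sets out from diazo ketone 12 and comes back at target 23. Ethynyl(trimethyl)silane F8 (purchased), an ordinary terminal alkyne whose acetylide cannot disproportionate, would be taken through the sequence of step 9 to trimethyl({[tri(propan-2-yl)silyl]oxy}ethynyl)silane F9. Its silylated carbon terminus is crowded, which should disfavour silylation at carbon by the bulky triflate. Benzannulation of 12 with F9 under the conditions of step 10 would give 5-hydroxy-3-(methoxymethoxy)-2-(4-methoxyphenyl)-8-(2-methylbut-3-en-2-yl)-6-(trimethylsilyl)-7-{[tri(propan-2-yl)silyl]oxy}-4H-chromen-4-one F10. Fluoride would then give 5,7-dihydroxy-3-(methoxymethoxy)-2-(4-methoxyphenyl)-8-(2-methylbut-3-en-2-yl)-6-(trimethylsilyl)-4H-chromen-4-one F11. The acid stage of step 11 would remove both the acetal and, by ipso-protodesilylation of the very electron-rich ring, the C6 silyl group, giving 23. The price is a more hindered cycloaddition partner.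

**Step 7.** Acylation may occur at the enolate oxygen instead of carbon, to which hindered acyl chlorides are prone. Proton transfer from product to unreacted dienolate may also cause incomplete conversion or double acylation.

The fallback sets out from 7 (with acid 8 as the source of the side chain) and comes back at ketone 11. Acid 8 would be reduced (LiAlH4) to 2,2-dimethylbut-3-en-1-ol F12 and oxidised (Swern) to 2,2-dimethylbut-3-enal F13. Aldol addition of dienolate 10 to this non-enolisable aldehyde, where acylation at oxygen is not possible, would give racemic 6-(2-hydroxy-3,3-dimethylpent-4-en-1-yl)-3-(methoxymethoxy)-2-(4-methoxyphenyl)-4H-pyran-4-one F14. Dess–Martin oxidation would then give 11.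

**Step 8.** Diazo transfer may be slow or incomplete at a methylene that is shielded by the neighbouring quaternary carbon and only vinylogously activated on one side, leaving time for base-induced decomposition.

The fallback sets out from 11 and comes back at 12 by detrifluoroacetylative diazo transfer. The lithium enolate of 11 (LiN(SiMe3)2, THF, −78 °C) would be acylated with 2,2,2-trifluoroethyl trifluoroacetate to 3-(methoxymethoxy)-2-(4-methoxyphenyl)-6-(1,1,1-trifluoro-5,5-dimethyl-2,4-dioxohept-6-en-3-yl)-4H-pyran-4-one F15. Methanesulfonyl azide and Et3N in MeCN would then transfer the diazo group with loss of the trifluoroacetyl group, giving 12.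

## Further compounds

F1 | step 10 | 5,7-dihydroxy-4H-chromen-4-one | O=c1ccoc2cc(O)cc(O)c12
F2 | step 10 | 5,7-bis(methoxymethoxy)-4H-chromen-4-one | COCOc1cc(OCOC)c2c(=O)ccoc2c1
F3 | step 10 | 5,7-bis(methoxymethoxy)-2-(4-methoxyphenyl)-2,3-dihydro-4H-chromen-4-one (racemic) | COCOc1cc(OCOC)c2c(c1)OC(c1ccc(OC)cc1)CC2=O
F4 | step 10 | 5,7-bis(methoxymethoxy)-2-(4-methoxyphenyl)-4H-chromen-4-one | COCOc1cc(OCOC)c2c(=O)cc(-c3ccc(OC)cc3)oc2c1
F5 | step 10 | 4,6-bis(methoxymethoxy)-1a-(4-methoxyphenyl)-1a,7a-dihydro-7H-oxireno[2,3-b]chromen-7-one (racemic) | COCOc1cc(OCOC)c2c(c1)OC1(c3ccc(OC)cc3)OC1C2=O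
F6 | step 10 | 3,5,7-trihydroxy-2-(4-methoxyphenyl)-4H-chromen-4-one | COc1ccc(-c2oc3cc(O)cc(O)c3c(=O)c2O)cc1
F7 | step 10 | 3,5-dihydroxy-2-(4-methoxyphenyl)-7-[(3-methylbut-2-en-1-yl)oxy]-4H-chromen-4-one | COc1ccc(-c2oc3cc(OCC=C(C)C)cc(O)c3c(=O)c2O)cc1
F8 | step 9 | ethynyl(trimethyl)silane | C#C[Si](C)(C)C
F9 | step 9 | trimethyl({[tri(propan-2-yl)silyl]oxy}ethynyl)silane | CC(C)[Si](OC#C[Si](C)(C)C)(C(C)C)C(C)C
F10 | step 9 | 5-hydroxy-3-(methoxymethoxy)-2-(4-methoxyphenyl)-8-(2-methylbut-3-en-2-yl)-6-(trimethylsilyl)-7-{[tri(propan-2-yl)silyl]oxy}-4H-chromen-4-one | C=CC(C)(C)c1c(O[Si](C(C)C)(C(C)C)C(C)C)c([Si](C)(C)C)c(O)c2c(=O)c(OCOC)c(-c3ccc(OC)cc3)oc12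
F11 | step 9 | 5,7-dihydroxy-3-(methoxymethoxy)-2-(4-methoxyphenyl)-8-(2-methylbut-3-en-2-yl)-6-(trimethylsilyl)-4H-chromen-4-one | C=CC(C)(C)c1c(O)c([Si](C)(C)C)c(O)c2c(=O)c(OCOC)c(-c3ccc(OC)cc3)oc12
F12 | step 7 | 2,2-dimethylbut-3-en-1-ol | C=CC(C)(C)CO
F13 | step 7 | 2,2-dimethylbut-3-enal | C=CC(C)(C)C=O
F14 | step 7 | 6-(2-hydroxy-3,3-dimethylpent-4-en-1-yl)-3-(methoxymethoxy)-2-(4-methoxyphenyl)-4H-pyran-4-one (racemic) | COCOc1c(-c2ccc(OC)cc2)oc(CC(O)C(C)(C)C=C)cc1=O
F15 | step 8 | 3-(methoxymethoxy)-2-(4-methoxyphenyl)-6-(1,1,1-trifluoro-5,5-dimethyl-2,4-dioxohept-6-en-3-yl)-4H-pyran-4-one | COCOc1c(-c2ccc(OC)cc2)oc(C(C(=O)C(F)(F)F)C(=O)C(C)(C)C=C)cc1=O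
A1 | alternative 1 | 4,6-bis(methoxymethoxy)-3,3-dimethyl-1-benzofuran-2(3H)-one | COCOc1cc(OCOC)c2c(c1)OC(=O)C2(C)C
A2 | alternative 1 | 4,6-bis(methoxymethoxy)-1-benzofuran-2(3H)-one | COCOc1cc(OCOC)c2c(c1)OC(=O)C2
A3 | alternative 1 | 3,5-bis(methoxymethoxy)-2-(2-methylbut-3-en-2-yl)phenol | C=CC(C)(C)c1c(O)cc(OCOC)cc1OCOC
A4 | alternative 2 | 5,7-bis(methoxymethoxy)-2-(4-methoxyphenyl)-8-(2-methylbut-3-en-2-yl)-3-[2-(trimethylsilyl)ethoxy]-4H-chromen-4-one | C=CC(C)(C)c1c(OCOC)cc(OCOC)c2c(=O)c(OCC[Si](C)(C)C)c(-c3ccc(OC)cc3)oc12
A5 | alternative 2 | 2-(chlorocarbonyl)-3,5-bis(methoxymethoxy)-6-(2-methylbut-3-en-2-yl)phenyl 4-methoxybenzoate | C=CC(C)(C)c1c(OCOC)cc(OCOC)c(C(=O)Cl)c1OC(=O)c1ccc(OC)cc1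
A6 | alternative 2 | triphenyl{[2-(trimethylsilyl)ethoxy]methylidene}-λ5-phosphane | C[Si](C)(C)CCOC=P(c1ccccc1)(c1ccccc1)c1ccccc1
A7 | alternative 3 | (2R,3R)-3-hydroxy-5,7-bis(methoxymethoxy)-2-(4-methoxyphenyl)-8-(2-methylbut-3-en-2-yl)-2,3-dihydro-4H-chromen-4-one (trans, one enantiomer of the racemate drawn) | O[C@@H]1[C@@H](c2ccc(OC)cc2)Oc2c(C(C)(C)C=C)c(OCOC)cc(OCOC)c2C1=O
A8 | alternative 3 | 2-[1-(4-methoxyphenyl)-2-oxoethoxy]-4,6-bis(methoxymethoxy)-3-(2-methylbut-3-en-2-yl)benzaldehyde (racemic) | C=CC(C)(C)c1c(OCOC)cc(OCOC)c(C=O)c1OC(C=O)c1ccc(OC)cc1
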